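A direct plan would oxidise 4-bromo-2,6-dimethoxyphenol A1 to 5-bromo-3-methoxy-o-benzoquinone A2 and set the stereocentre C8 by a cinchona-catalysed [4+2] cycloaddition with methylketene A3, which would give the benzodioxinone lactone A4;
aminolysis to the phenolic Weinreb amide A5, re-methylation to the dimethoxy Weinreb amide A6, Stille coupling to the cinnamyl alcohol amide A7 and addition of the aryl Grignard reagent A8 would then give the target.
Weakest steps: (a) the quinone–ketene cycloaddition that creates the stereocentre would have no precedent on a monohalogenated methoxy-o-quinone, so both the enantioselectivity and the choice of quinone oxygen would be unsecured, on a quinone too unstable to store;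
(b) the oxidative demethylation and later re-methylation would take one OMe off ring B and put it back, a dearomatisation/rearomatisation detour that builds nothing;
(c) the final Grignard addition would expose a free allylic alcohol and the base-labile α-aryloxy ketone to an excess of a basic organometallic, at the end of a fully linear sequence that carries the costly stereocentre through three further steps.

**Retrosynthetic overview** (C7 = ketone carbon, C8 = stereocentre, C9 = methyl; ring A = 3,4,5-trimethoxyphenyl, ring B = 2,6-dimethoxyphenoxy ring)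
The C9 methyl group and the C8–H bond are disconnected together: target 6 is traced to the achiral 2-aryloxy enone 5 (C7=O conjugated to C8=C9H2), whose enzymatic reduction adds hydride at C9 and a proton at C8 and so creates the only stereocentre in the last step.
Enone 5 comes from Mannich methylenation (C9 from formaldehyde) of the α-aryloxy acetophenone 3, itself the SN2 product (achiral C8–O bond) of bromo ketone 1 (ring A, C7, C8) and sinapyl alcohol 2 (ring B with its (E)-hydroxypropenyl chain).
No ring is formed: ring A and ring B are bought intact and joined first, and the stereocentre comes last.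
The design has no quinone, no demethylation/re-methylation, no organometallic reagent and no protecting group, and the labile C8 stereocentre never meets a base.

Key step: step 3

Assumption: 1 and (E)-sinapyl alcohol 2 are purchased, and a panel of ene-reductases covering both protonation senses is available for screening.

Step 1
Reactants: 1 2-bromo-1-(3,4,5-trimethoxyphenyl)ethan-1-one; 2 (E)-sinapyl alcohol [4-((E)-3-hydroxyprop-1-en-1-yl)-2,6-dimethoxyphenol]
Product: 3 2-{4-[(E)-3-hydroxyprop-1-en-1-yl]-2,6-dimethoxyphenoxy}-1-(3,4,5-trimethoxyphenyl)ethan-1-one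
Conditions: K2CO3 (1.5 equiv), acetone, rt → 40 °C, Ar, dark
Reagents that add atoms: none
Why: Williamson ether synthesis, in which K2CO3 deprotonates only the phenol and the α-bromo ketone is reactive enough in SN2 for the di-ortho-substituted phenoxide, so the allylic OH should need no protection.

Step 2
Reactants: 3 2-{4-[(E)-3-hydroxyprop-1-en-1-yl]-2,6-dimethoxyphenoxy}-1-(3,4,5-trimethoxyphenyl)ethan-1-one
Product: 5 2-{4-[(E)-3-hydroxyprop-1-en-1-yl]-2,6-dimethoxyphenoxy}-1-(3,4,5-trimethoxyphenyl)prop-2-en-1-one, via β-diisopropylamino ketone 4 (not isolated)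
Conditions: (CH2O)n (3 equiv), iPr2NH·CF3CO2H (1.0 equiv), THF, 65 °C; aq NaHCO3 work-up
Reagents that add atoms: formaldehyde (as paraformaldehyde), C=O
Why: Mannich α-methylenation of an aryl ketone, in which the enol of 3 (C8 is the only enolisable position) attacks the iminium ion and the Mannich base 4 loses the amine by E1cB because C8–H is acidified by C7=O and the aryloxy group; the weakly acidic ammonium salt should leave the cinnamyl alcohol intact.

Step 3
Reactants: 5 2-{4-[(E)-3-hydroxyprop-1-en-1-yl]-2,6-dimethoxyphenoxy}-1-(3,4,5-trimethoxyphenyl)prop-2-en-1-one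
Product: 6 (2R)-2-{4-[(E)-3-hydroxyprop-1-en-1-yl]-2,6-dimethoxyphenoxy}-1-(3,4,5-trimethoxyphenyl)propan-1-one (CNP0171423.1)
Conditions: ene-reductase (FMN-dependent, old yellow enzyme family; panel member selected for Si-face protonation at C8), NADP+ (2 mol %), glucose dehydrogenase, D-glucose (2 equiv), KH2PO4/K2HPO4 buffer pH 7.0–MTBE (1:1), 30 °C, N2, dark
Reagents that add atoms: none
Why: Proposed new method: ene-reductases are known to reduce α-alkoxy and α-acyloxy enones to O-protected acyloins and α-methylene ketones with Cα set by protonation, but not yet a 1-aryl-2-aryloxyprop-2-en-1-one, which is the extension proposed here. The C7=O of 5 should bind to the histidine/asparagine (or histidine/histidine) pair above the reduced flavin, FMNH2 should deliver hydride from N5 to the unhindered terminal C9, and the conserved tyrosine should protonate C8 on the opposite face, a net anti addition of H2 that closes no ring. The new stereocentre C8 is controlled only by the binding mode in the active site: protonation on the Si face of C8 (OAr > C7 > C9) gives (R), and a panel of wild-type enzymes with binding-mode-flipping variants should supply that sense. Chemoselectivity is secured by the mechanism, since flavin hydride adds only to a carbonyl-polarised C=C, so the cinnamyl C=C, the ketone and the free OH should stay untouched without protection. Retention of configuration needs the labile C8–H to escape enolisation, which pH 7, 30 °C and continuous extraction of 6 into MTBE should secure.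

**Compound list**
1 | 2-bromo-1-(3,4,5-trimethoxyphenyl)ethan-1-one | COc1cc(C(=O)CBr)cc(OC)c1OC | starting material
2 | (E)-sinapyl alcohol, 4-[(E)-3-hydroxyprop-1-en-1-yl]-2,6-dimethoxyphenol | COc1cc(/C=C/CO)cc(OC)c1O | starting material
3 | 2-{4-[(E)-3-hydroxyprop-1-en-1-yl]-2,6-dimethoxyphenoxy}-1-(3,4,5-trimethoxyphenyl)ethan-1-one | COc1cc(C(=O)COc2c(OC)cc(/C=C/CO)cc2OC)cc(OC)c1OC | intermediate
4 | rac-3-(diisopropylamino)-2-{4-[(E)-3-hydroxyprop-1-en-1-yl]-2,6-dimethoxyphenoxy}-1-(3,4,5-trimethoxyphenyl)propan-1-one | COc1cc(C(=O)C(CN(C(C)C)C(C)C)Oc2c(OC)cc(/C=C/CO)cc2OC)cc(OC)c1OC | intermediate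
5 | 2-{4-[(E)-3-hydroxyprop-1-en-1-yl]-2,6-dimethoxyphenoxy}-1-(3,4,5-trimethoxyphenyl)prop-2-en-1-one | COc1cc(C(=O)C(=C)Oc2c(OC)cc(/C=C/CO)cc2OC)cc(OC)c1OC | intermediate
6 | (2R)-2-{4-[(E)-3-hydroxyprop-1-en-1-yl]-2,6-dimethoxyphenoxy}-1-(3,4,5-trimethoxyphenyl)propan-1-one | COc1cc(C(=O)[C@@H](C)Oc2c(OC)cc(/C=C/CO)cc2OC)cc(OC)c1OC | target

Total step count: 3. Longest linear sequence: 3 steps (1 + 2 → 3 → 5 → 6).

**Steps most likely to fail, with fallbacks**

Step 3 (proposed new method). The bulky diaryl substrate may bind poorly in the active site, protonation of C8 may occur on both faces, or the product may slowly enolise in the buffer. Fallback from 5 to 6 by known chemistry: conjugate reduction without stereocontrol with [(Ph3P)CuH]6 in wet THF at rt should give racemic 2-{4-[(E)-3-hydroxyprop-1-en-1-yl]-2,6-dimethoxyphenoxy}-1-(3,4,5-trimethoxyphenyl)propan-1-one F1. Preparative chromatography on a polysaccharide chiral stationary phase should then deliver 6. The unwanted (2S)-2-{4-[(E)-3-hydroxyprop-1-en-1-yl]-2,6-dimethoxyphenoxy}-1-(3,4,5-trimethoxyphenyl)propan-1-one F2 would be racemised back to F1 with DBU in MeCN and recycled, so the stereocentre is obtained by resolution with recycling instead of by asymmetric catalysis.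

Step 2. The ammonium salt at 65 °C may ionise or etherify the electron-rich cinnamyl alcohol, or the enone may undergo oxa-Michael oligomerisation with the free OH. Fallback from 3 to 5 by aldol/E1cB instead of Mannich chemistry: hydroxymethylation of 3 with aqueous CH2O and K2CO3 in EtOH at rt should give rac-3-hydroxy-2-{4-[(E)-3-hydroxyprop-1-en-1-yl]-2,6-dimethoxyphenoxy}-1-(3,4,5-trimethoxyphenyl)propan-1-one F3, and Ac2O/pyridine should convert it into the diacetate rac-(E)-3-(4-{[1-acetoxy-3-oxo-3-(3,4,5-trimethoxyphenyl)propan-2-yl]oxy}-3,5-dimethoxyphenyl)prop-2-en-1-yl acetate F4. DBU in CH2Cl2 at 0 °C should then remove acetic acid only from the β-acetoxy ketone and give (E)-3-{3,5-dimethoxy-4-[3-oxo-3-(3,4,5-trimethoxyphenyl)prop-1-en-2-yl]oxyphenyl}prop-2-en-1-yl acetate F5, and hydrolysis of the allylic acetate with Candida antarctica lipase B at pH 7 in buffer/MTBE should return to 5 without exposing the enone to an alkoxide.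

Step 1. The sinapyl phenoxide may be air-oxidised or may polymerise, and the acidic CH2 of 3 may be alkylated a second time. Fallback from 1 to 3, in which the side chain is made by C–H oxidation on a robust phenol: 1 and purchased 4-allyl-2,6-dimethoxyphenol F6 with K2CO3 in acetone should give 2-(4-allyl-2,6-dimethoxyphenoxy)-1-(3,4,5-trimethoxyphenyl)ethan-1-one F7. Linear allylic C–H acetoxylation with Pd(OAc)2 (10 mol %) and 1,4-benzoquinone in DMSO/AcOH at 40 °C should then give (E)-3-{3,5-dimethoxy-4-[2-oxo-2-(3,4,5-trimethoxyphenyl)ethoxy]phenyl}prop-2-en-1-yl acetate F8, and methanolysis with K2CO3 in MeOH at 0 °C (no stereocentre is present yet) should give 3.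

**Further compounds**
F1 | step 3 | rac-2-{4-[(E)-3-hydroxyprop-1-en-1-yl]-2,6-dimethoxyphenoxy}-1-(3,4,5-trimethoxyphenyl)propan-1-one | COc1cc(C(=O)C(C)Oc2c(OC)cc(/C=C/CO)cc2OC)cc(OC)c1OC
F2 | step 3 | (2S)-2-{4-[(E)-3-hydroxyprop-1-en-1-yl]-2,6-dimethoxyphenoxy}-1-(3,4,5-trimethoxyphenyl)propan-1-one | COc1cc(C(=O)[C@H](C)Oc2c(OC)cc(/C=C/CO)cc2OC)cc(OC)c1OC
F3 | step 2 | rac-3-hydroxy-2-{4-[(E)-3-hydroxyprop-1-en-1-yl]-2,6-dimethoxyphenoxy}-1-(3,4,5-trimethoxyphenyl)propan-1-one | COc1cc(C(=O)C(CO)Oc2c(OC)cc(/C=C/CO)cc2OC)cc(OC)c1OC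
F4 | step 2 | rac-(E)-3-(4-{[1-acetoxy-3-oxo-3-(3,4,5-trimethoxyphenyl)propan-2-yl]oxy}-3,5-dimethoxyphenyl)prop-2-en-1-yl acetate | COc1cc(C(=O)C(COC(C)=O)Oc2c(OC)cc(/C=C/COC(C)=O)cc2OC)cc(OC)c1OC
F5 | step 2 | (E)-3-{3,5-dimethoxy-4-[3-oxo-3-(3,4,5-trimethoxyphenyl)prop-1-en-2-yl]oxyphenyl}prop-2-en-1-yl acetate | COc1cc(C(=O)C(=C)Oc2c(OC)cc(/C=C/COC(C)=O)cc2OC)cc(OC)c1OC
F6 | step 1 | 4-allyl-2,6-dimethoxyphenol | COc1cc(CC=C)cc(OC)c1O
F7 | step 1 | 2-(4-allyl-2,6-dimethoxyphenoxy)-1-(3,4,5-trimethoxyphenyl)ethan-1-one | COc1cc(C(=O)COc2c(OC)cc(CC=C)cc2OC)cc(OC)c1OC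
F8 | step 1 | (E)-3-{3,5-dimethoxy-4-[2-oxo-2-(3,4,5-trimethoxyphenyl)ethoxy]phenyl}prop-2-en-1-yl acetate | COc1cc(C(=O)COc2c(OC)cc(/C=C/COC(C)=O)cc2OC)cc(OC)c1OC
A1 | direct plan | 4-bromo-2,6-dimethoxyphenol | COc1cc(Br)cc(OC)c1O
A2 | direct plan | 5-bromo-3-methoxycyclohexa-3,5-diene-1,2-dione | COC1=CC(Br)=CC(=O)C1=O
A3 | direct plan | methylketene | CC=C=O
A4 | direct plan | (3R)-7-bromo-5-methoxy-3-methyl-1,4-benzodioxin-2(3H)-one | C[C@H]1Oc2c(OC)cc(Br)cc2OC1=O
A5 | direct plan | (2R)-2-(4-bromo-2-hydroxy-6-methoxyphenoxy)-N-methoxy-N-methylpropanamide | C[C@@H](Oc1c(O)cc(Br)cc1OC)C(=O)N(C)OC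
A6 | direct plan | (2R)-2-(4-bromo-2,6-dimethoxyphenoxy)-N-methoxy-N-methylpropanamide | C[C@@H](Oc1c(OC)cc(Br)cc1OC)C(=O)N(C)OC
A7 | direct plan | (2R)-2-{4-[(E)-3-hydroxyprop-1-en-1-yl]-2,6-dimethoxyphenoxy}-N-methoxy-N-methylpropanamide | C[C@@H](Oc1c(OC)cc(/C=C/CO)cc1OC)C(=O)N(C)OC
A8 | direct plan | 3,4,5-trimethoxyphenylmagnesium bromide | COc1cc([Mg]Br)cc(OC)c1OC
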